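**Retrosynthetic overview**
1. The target comes from mixed-anhydride angeloylation of the C2 alcohol of a tetracyclic diol; its 5β,11-ether bridge and 4α-OH come from acid-triggered 5-exo opening of a 4α,5α-epoxide (directed by the 2α-OH) by the C11 hydroxyl.
2. C11 (O, Me) comes from convex-face hydroxylation, then convex-face methylation, of a cis-fused 12,8-lactone; the lactone comes from acrylate ring-closing metathesis to a butenolide and convex-face hydrogenation; C8 from CBS reduction of an α-methylene ketone; C10 from methyl 1,4-addition.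
3. Ring B comes from enone ring-closing metathesis of a cyclopentene carrying a C1 vinyl group and a C5 3-oxopent-4-enyl chain.
4. Ring A comes from (S)-4-silyloxycyclopentenone by α-iodination/Negishi coupling, vinyl 1,4-addition with enolate triflation, and methyl cross-coupling.
5. Absolute configuration comes from esterase desymmetrisation of meso cis-3,5-diacetoxycyclopentene; ring order: A, then B, then lactone, then ether bridge.

Assumption: guaiane numbering is used for the bi- to tetracyclic compounds (ring A = C1–C5 with C15 on C4; ring B = C1, C5–C10 with C14 on C10; C11–C13 on C7), α is the face of H-1 and β the face of the lactone and ether oxygens, TBS = tert-butyldimethylsilyl, MOP = 2-methoxypropan-2-yl, and the SMILES strings are authoritative.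

**Route**

Step 1
Reactants: 1 cis-cyclopent-4-ene-1,3-diyl diacetate (meso)
Product: 2 (1R,4S)-4-hydroxycyclopent-2-en-1-yl acetate
Conditions: electric-eel acetylcholinesterase (an esterase), 0.1 M sodium phosphate buffer pH 6.9, rt
Reagents that add atoms: none
Why: Enzymatic desymmetrisation by enantiotopos-selective ester hydrolysis cleaves only one of the two mirror-related acetates of the meso diester, setting both carbinol centres in high ee, the free (S)-carbinol becoming C2 of the target.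

Step 2
Reactants: 2 (1R,4S)-4-hydroxycyclopent-2-en-1-yl acetate
Product: 3 (1R,4S)-4-[(tert-butyldimethylsilyl)oxy]cyclopent-2-en-1-yl acetate
Conditions: TBSCl, imidazole, DMF, rt
Reagents that add atoms: tert-butyldimethylsilyl chloride, CC(C)(C)[Si](C)(C)Cl
Why: Standard imidazole-promoted silylation protects the future C2 oxygen as a robust silyl ether without touching the stereocentres.

Step 3
Reactants: 3 (1R,4S)-4-[(tert-butyldimethylsilyl)oxy]cyclopent-2-en-1-yl acetate
Product: 4 (1R,4S)-4-[(tert-butyldimethylsilyl)oxy]cyclopent-2-en-1-ol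
Conditions: K2CO3 (0.2 equiv), MeOH, 0 °C
Reagents that add atoms: none
Why: Base-catalysed transesterification (methanolysis) removes the acetate while the silyl ether is stable.

Step 4
Reactants: 4 (1R,4S)-4-[(tert-butyldimethylsilyl)oxy]cyclopent-2-en-1-ol
Product: 5 (4S)-4-[(tert-butyldimethylsilyl)oxy]cyclopent-2-en-1-one
Conditions: MnO2 (activated, excess), CH2Cl2, rt
Reagents that add atoms: none
Why: Chemoselective allylic alcohol oxidation gives the enone under neutral conditions that neither eliminate the β-silyloxy group nor touch the C4 stereocentre.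

Step 5
Reactants: 5 (4S)-4-[(tert-butyldimethylsilyl)oxy]cyclopent-2-en-1-one
Product: 6 (4S)-4-[(tert-butyldimethylsilyl)oxy]-2-iodocyclopent-2-en-1-one
Conditions: I2, pyridine, CH2Cl2, 0 °C to rt
Reagents that add atoms: iodine, II
Why: α-Iodination of the enone by the Johnson protocol (pyridine 1,4-addition, iodination of the enolate, loss of pyridine) installs the cross-coupling handle at the future C5.

Step 6
Reactants: 6 (4S)-4-[(tert-butyldimethylsilyl)oxy]-2-iodocyclopent-2-en-1-one; 7 ethyl 3-iodopropanoate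
Product: 9 ethyl 3-[(3S)-3-[(tert-butyldimethylsilyl)oxy]-5-oxocyclopent-1-en-1-yl]propanoate, via (3-ethoxy-3-oxopropyl)zinc iodide 8 (not isolated)
Conditions: 7, Zn dust (Me3SiCl-activated), THF, 35 °C; then 6, Pd2(dba)3 (2.5 mol%), P(2-furyl)3 (10 mol%), THF/DMF, rt
Reagents that add atoms: none
Why: Negishi coupling (oxidative addition of zerovalent palladium into the alkenyl C–I bond, transmetalation from the zinc homoenolate, reductive elimination) joins C5 to C6 under neutral conditions that spare the β-silyloxy enone.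

Step 7
Reactants: 9 ethyl 3-[(3S)-3-[(tert-butyldimethylsilyl)oxy]-5-oxocyclopent-1-en-1-yl]propanoate
Product: 11 ethyl 3-[(4S,5S)-4-[(tert-butyldimethylsilyl)oxy]-5-ethenyl-2-[(trifluoromethanesulfonyl)oxy]cyclopent-1-en-1-yl]propanoate, via bromomagnesium enolate 10 (not isolated)
Conditions: CH2=CHMgBr (1.5 equiv), CuBr·SMe2 (10 mol%), THF, −78 °C; then PhNTf2, −78 to 0 °C
Reagents that add atoms: vinylmagnesium bromide, C=C[Mg]Br; N-phenylbis(trifluoromethanesulfonimide), O=S(=O)(N(c1ccccc1)S(=O)(=O)C(F)(F)F)C(F)(F)F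
Why: Copper-catalysed 1,4-addition delivers the vinyl group anti to the adjacent silyloxy group (sets C1, H-1 α), and O-triflation of the regiodefined enolate fixes the future C4=C5 alkene position.

Step 8
Reactants: 11 ethyl 3-[(4S,5S)-4-[(tert-butyldimethylsilyl)oxy]-5-ethenyl-2-[(trifluoromethanesulfonyl)oxy]cyclopent-1-en-1-yl]propanoate
Product: 12 ethyl 3-[(4S,5S)-4-[(tert-butyldimethylsilyl)oxy]-5-ethenyl-2-methylcyclopent-1-en-1-yl]propanoate
Conditions: MeMgBr (1.3 equiv), Fe(acac)3 (5 mol%), THF/NMP, −30 °C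
Reagents that add atoms: methylmagnesium bromide, C[Mg]Br
Why: Iron-catalysed Kumada-type cross-coupling of the alkenyl triflate is much faster than Grignard addition to the ester and installs C15 on the tetrasubstituted C4=C5 alkene.

Step 9
Reactants: 12 ethyl 3-[(4S,5S)-4-[(tert-butyldimethylsilyl)oxy]-5-ethenyl-2-methylcyclopent-1-en-1-yl]propanoate
Product: 13 3-[(4S,5S)-4-[(tert-butyldimethylsilyl)oxy]-5-ethenyl-2-methylcyclopent-1-en-1-yl]-N-methoxy-N-methylpropanamide
Conditions: MeNH(OMe)·HCl, iPrMgCl, THF, −20 °C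
Reagents that add atoms: N,O-dimethylhydroxylamine hydrochloride, CNOC.Cl
Why: Aminolysis of the ester by the magnesium amide formed in the flask gives the Weinreb amide directly.

Step 10
Reactants: 13 3-[(4S,5S)-4-[(tert-butyldimethylsilyl)oxy]-5-ethenyl-2-methylcyclopent-1-en-1-yl]-N-methoxy-N-methylpropanamide
Product: 14 5-[(4S,5S)-4-[(tert-butyldimethylsilyl)oxy]-5-ethenyl-2-methylcyclopent-1-en-1-yl]pent-1-en-3-one
Conditions: CH2=CHMgBr, THF, 0 °C; cold aq. HCl quench
Reagents that add atoms: vinylmagnesium bromide, C=C[Mg]Br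
Why: Weinreb ketone synthesis, in which the chelated tetrahedral intermediate prevents over-addition and releases the vinyl ketone (C8, C9) only on acidic quench.

Step 11
Reactants: 14 5-[(4S,5S)-4-[(tert-butyldimethylsilyl)oxy]-5-ethenyl-2-methylcyclopent-1-en-1-yl]pent-1-en-3-one
Product: 15 2α-[(tert-butyldimethylsilyl)oxy]-11,12,13,14-tetranor-1αH-guaia-4,9-dien-8-one
Conditions: second-generation Grubbs catalyst RuCl2(=CHPh)(PCy3)(H2IMes) (5 mol%), CH2Cl2 (5 mM), 40 °C
Reagents that add atoms: none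
Why: Ring-closing metathesis between the vinyl ketone and the C1 vinyl group closes the seven-membered enone (ring B) while the tetrasubstituted C4=C5 alkene is inert.

Step 12
Reactants: 15 2α-[(tert-butyldimethylsilyl)oxy]-11,12,13,14-tetranor-1αH-guaia-4,9-dien-8-one
Product: 17 7ξ-[(dimethylamino)methyl]-2α-[(tert-butyldimethylsilyl)oxy]-11,12,13,14-tetranor-1αH-guaia-4,9-dien-8-one, via lithium dienolate 16 (not isolated)
Conditions: LiN(iPr)2, THF, −78 °C; then CH2=NMe2+ I−, −78 to 0 °C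
Reagents that add atoms: dimethylmethylideneammonium iodide, C=[N+](C)C.[I-]
Why: Kinetic α′-deprotonation of the enone followed by a Mannich reaction with Eschenmoser's salt functionalises C7 regiospecifically, the C7 configuration being irrelevant because it is erased in step 14.

Step 13
Reactants: 17 7ξ-[(dimethylamino)methyl]-2α-[(tert-butyldimethylsilyl)oxy]-11,12,13,14-tetranor-1αH-guaia-4,9-dien-8-one
Product: 19 7ξ-[(dimethylamino)methyl]-2α-[(tert-butyldimethylsilyl)oxy]-11,12,13-trinor-1αH,10βH-guai-4-en-8-one, via bromomagnesium enolate 18 (not isolated)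
Conditions: MeMgBr (1.5 equiv), CuBr·SMe2 (10 mol%), THF, −40 °C; aq. NH4Cl
Reagents that add atoms: methylmagnesium bromide, C[Mg]Br
Why: Copper-catalysed conjugate addition delivers the methyl group to C10 anti to the C1–C2 bond of ring A (the usual trans selectivity next to a γ-stereocentre), giving the 10α-methyl (10R) centre.

Step 14
Reactants: 19 7ξ-[(dimethylamino)methyl]-2α-[(tert-butyldimethylsilyl)oxy]-11,12,13-trinor-1αH,10βH-guai-4-en-8-one
Product: 21 7-methylidene-2α-[(tert-butyldimethylsilyl)oxy]-11,12,13-trinor-1αH,10βH-guai-4-en-8-one, via trimethylammonium iodide 20 (not isolated)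
Conditions: MeI, CH2Cl2, rt; then NaHCO3, CH2Cl2/H2O, rt
Reagents that add atoms: none
Why: Quaternisation and mild-base β-elimination of trimethylamine (Mannich-base route to α-methylene ketones) places an exocyclic alkene at C7 only.

Step 15
Reactants: 21 7-methylidene-2α-[(tert-butyldimethylsilyl)oxy]-11,12,13-trinor-1αH,10βH-guai-4-en-8-one
Product: 22 7-methylidene-2α-[(tert-butyldimethylsilyl)oxy]-11,12,13-trinor-1αH,8αH,10βH-guai-4-en-8β-ol
Conditions: (S)-2-methyl-CBS-oxazaborolidine (20 mol%), catecholborane, toluene, −78 °C; then MeOH, aq. NaOH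
Reagents that add atoms: none
Why: Corey–Bakshi–Shibata reduction under catalyst control, with the alkenyl (C7) side as the large group and the C9 methylene as the small one, delivers hydride to the α face and sets the 8β (8R) carbinol.

Step 16
Reactants: 22 7-methylidene-2α-[(tert-butyldimethylsilyl)oxy]-11,12,13-trinor-1αH,8αH,10βH-guai-4-en-8β-ol
Product: 23 7-methylidene-2α-[(tert-butyldimethylsilyl)oxy]-11,12,13-trinor-1αH,8αH,10βH-guai-4-en-8β-yl prop-2-enoate
Conditions: acryloyl chloride, Et3N, DMAP (cat.), CH2Cl2, −20 °C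
Reagents that add atoms: acryloyl chloride, C=CC(=O)Cl
Why: Simple O-acylation of the secondary allylic alcohol attaches the two lactone carbons (C12 and C11) to O-8 with retention at C8.

Step 17
Reactants: 23 7-methylidene-2α-[(tert-butyldimethylsilyl)oxy]-11,12,13-trinor-1αH,8αH,10βH-guai-4-en-8β-yl prop-2-enoate
Product: 24 2α-[(tert-butyldimethylsilyl)oxy]-13-nor-1αH,8αH,10βH-guaia-4,7(11)-dien-12,8β-olide
Conditions: second-generation Grubbs catalyst RuCl2(=CHPh)(PCy3)(H2IMes) (10 mol%), toluene (2 mM), 80 °C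
Reagents that add atoms: none
Why: Ring-closing metathesis of the acrylate with the 1,1-disubstituted exocyclic alkene forms the fused butenolide (C7=C11) with loss of ethene.

Step 18
Reactants: 24 2α-[(tert-butyldimethylsilyl)oxy]-13-nor-1αH,8αH,10βH-guaia-4,7(11)-dien-12,8β-olide
Product: 25 2α-[(tert-butyldimethylsilyl)oxy]-13-nor-1αH,7αH,8αH,10βH-guai-4-en-12,8β-olide
Conditions: H2 (1 atm), Rh/Al2O3 (5 wt% Rh), EtOAc, rt
Reagents that add atoms: none
Why: Heterogeneous hydrogenation adds H2 to the conjugated trisubstituted alkene from the convex face (the face of H-8), setting H-7 α and giving the cis-fused lactone, while the tetrasubstituted C4=C5 alkene is untouched.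

Step 19
Reactants: 25 2α-[(tert-butyldimethylsilyl)oxy]-13-nor-1αH,7αH,8αH,10βH-guai-4-en-12,8β-olide
Product: 27 (11R)-11-hydroxy-2α-[(tert-butyldimethylsilyl)oxy]-13-nor-1αH,7αH,8αH,10βH-guai-4-en-12,8β-olide, via lithium enolate 26 (not isolated)
Conditions: LiN(SiMe3)2, THF, −78 °C; then 2-(phenylsulfonyl)-3-phenyloxaziridine, −78 °C; aq. NH4Cl
Reagents that add atoms: 2-(phenylsulfonyl)-3-phenyloxaziridine, O=S(=O)(N1OC1c1ccccc1)c1ccccc1
Why: Davis oxidation of the lactone enolate introduces the C11 oxygen from the convex face, a configuration that is inconsequential because C11 is planarised again in step 21.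

Step 20
Reactants: 27 (11R)-11-hydroxy-2α-[(tert-butyldimethylsilyl)oxy]-13-nor-1αH,7αH,8αH,10βH-guai-4-en-12,8β-olide
Product: 28 (11R)-11-[(2-methoxypropan-2-yl)oxy]-2α-[(tert-butyldimethylsilyl)oxy]-13-nor-1αH,7αH,8αH,10βH-guai-4-en-12,8β-olide
Conditions: 2-methoxypropene, pyridinium p-toluenesulfonate (5 mol%), CH2Cl2, 0 °C
Reagents that add atoms: 2-methoxypropene, COC(C)=C
Why: Acid-catalysed addition of the alcohol to the enol ether gives a base- and fluoride-stable but very acid-labile mixed ketal (MOP ether).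

Step 21
Reactants: 28 (11R)-11-[(2-methoxypropan-2-yl)oxy]-2α-[(tert-butyldimethylsilyl)oxy]-13-nor-1αH,7αH,8αH,10βH-guai-4-en-12,8β-olide
Product: 30 (11S)-11-[(2-methoxypropan-2-yl)oxy]-2α-[(tert-butyldimethylsilyl)oxy]-1αH,7αH,8αH,10βH-guai-4-en-12,8β-olide, via lithium enolate 29 (not isolated)
Conditions: LiN(iPr)2, THF/DMPU, −78 °C; then MeI, −78 to −40 °C
Reagents that add atoms: iodomethane, CI
Why: Enolate alkylation of the α-alkoxy lactone brings the methyl group in from the convex face (the face of H-7), forcing the C11 oxygen onto the concave face above ring B and so setting the quaternary (11S) centre.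

Step 22
Reactants: 30 (11S)-11-[(2-methoxypropan-2-yl)oxy]-2α-[(tert-butyldimethylsilyl)oxy]-1αH,7αH,8αH,10βH-guai-4-en-12,8β-olide
Product: 31 (11S)-2α-hydroxy-11-[(2-methoxypropan-2-yl)oxy]-1αH,7αH,8αH,10βH-guai-4-en-12,8β-olide
Conditions: Bu4NF, THF, 0 °C to rt
Reagents that add atoms: none
Why: Fluoride-mediated desilylation frees only the C2 alcohol because the MOP ketal is inert to fluoride.

Step 23
Reactants: 31 (11S)-2α-hydroxy-11-[(2-methoxypropan-2-yl)oxy]-1αH,7αH,8αH,10βH-guai-4-en-12,8β-olide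
Product: 32 (11S)-4α,5α-epoxy-2α-hydroxy-11-[(2-methoxypropan-2-yl)oxy]-1αH,7αH,8αH,10βH-guaian-12,8β-olide
Conditions: VO(acac)2 (5 mol%), tBuOOH (1.5 equiv), CH2Cl2, 0 °C to rt
Reagents that add atoms: tert-butyl hydroperoxide, CC(C)(C)OO
Why: Hydroxyl-directed vanadium-catalysed epoxidation, in which the homoallylic 2α-OH (a cyclopent-3-enol) delivers oxygen to the α face of the C4=C5 alkene, sets the C4–O bond while the masked C11 oxygen cannot compete.

Step 24
Reactants: 32 (11S)-4α,5α-epoxy-2α-hydroxy-11-[(2-methoxypropan-2-yl)oxy]-1αH,7αH,8αH,10βH-guaian-12,8β-olide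
Product: 34 (11S)-5β,11-epoxy-2α,4α-dihydroxy-1αH,7αH,8αH,10βH-guaian-12,8β-olide, via 11-hydroxy epoxide 33 (not isolated)
Conditions: camphorsulfonic acid (10 mol%), CH2Cl2/MeOH 10:1, 0 °C to rt
Reagents that add atoms: none
Why: Ketal methanolysis frees the concave C11 hydroxyl, which opens the protonated epoxide by 5-exo attack at C5 from the β face (inversion at C5, retention at C4), forming the tetrahydrofuran bridge and the 4α tertiary alcohol.

Step 25
Reactants: 34 (11S)-5β,11-epoxy-2α,4α-dihydroxy-1αH,7αH,8αH,10βH-guaian-12,8β-olide; 35 angelic acid, (Z)-2-methylbut-2-enoic acid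
Product: 37 (1R,2S,4R,5R,7S,8R,10R,11S)-2α-angeloyloxy-5β,11-epoxy-4α-hydroxy-1αH,7αH,8αH,10βH-guaian-12,8β-olide, via angelic 2,4,6-trichlorobenzoic anhydride 36 (not isolated)
Conditions: 35, 2,4,6-trichlorobenzoyl chloride, Et3N, toluene, rt; then 34, 80 °C
Reagents that add atoms: none
Why: Yamaguchi-type mixed-anhydride esterification run without nucleophilic catalyst acylates only the secondary C2 alcohol (the tertiary C4 alcohol is inert) and avoids Z-to-E isomerisation of the angelate.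

**Compound list**
1 | cis-cyclopent-4-ene-1,3-diyl diacetate (meso) | CC(=O)O[C@H]1C[C@@H](OC(C)=O)C=C1 | starting material
2 | (1R,4S)-4-hydroxycyclopent-2-en-1-yl acetate | O[C@H]1C[C@@H](OC(C)=O)C=C1 | intermediate
3 | (1R,4S)-4-[(tert-butyldimethylsilyl)oxy]cyclopent-2-en-1-yl acetate | CC(C)(C)[Si](C)(C)O[C@H]1C[C@@H](OC(C)=O)C=C1 | intermediate
4 | (1R,4S)-4-[(tert-butyldimethylsilyl)oxy]cyclopent-2-en-1-ol | CC(C)(C)[Si](C)(C)O[C@H]1C[C@@H](O)C=C1 | intermediate
5 | (4S)-4-[(tert-butyldimethylsilyl)oxy]cyclopent-2-en-1-one | CC(C)(C)[Si](C)(C)O[C@H]1CC(=O)C=C1 | intermediate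
6 | (4S)-4-[(tert-butyldimethylsilyl)oxy]-2-iodocyclopent-2-en-1-one | CC(C)(C)[Si](C)(C)O[C@H]1CC(=O)C(I)=C1 | intermediate
7 | ethyl 3-iodopropanoate | CCOC(=O)CCI | starting material
8 | (3-ethoxy-3-oxopropyl)zinc iodide | CCOC(=O)CC[Zn]I | intermediate
9 | ethyl 3-[(3S)-3-[(tert-butyldimethylsilyl)oxy]-5-oxocyclopent-1-en-1-yl]propanoate | CC(C)(C)[Si](C)(C)O[C@H]1CC(=O)C(CCC(=O)OCC)=C1 | intermediate
10 | bromomagnesium enolate of the vinyl 1,4-adduct of 9 (O–MgBr on C4, C4=C5, vinyl trans to OTBS) | CC(C)(C)[Si](C)(C)O[C@H]1CC(O[Mg]Br)=C(CCC(=O)OCC)[C@@H]1C=C | intermediate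
11 | ethyl 3-[(4S,5S)-4-[(tert-butyldimethylsilyl)oxy]-5-ethenyl-2-[(trifluoromethanesulfonyl)oxy]cyclopent-1-en-1-yl]propanoate | CC(C)(C)[Si](C)(C)O[C@H]1CC(OS(=O)(=O)C(F)(F)F)=C(CCC(=O)OCC)[C@@H]1C=C | intermediate
12 | ethyl 3-[(4S,5S)-4-[(tert-butyldimethylsilyl)oxy]-5-ethenyl-2-methylcyclopent-1-en-1-yl]propanoate | CC(C)(C)[Si](C)(C)O[C@H]1CC(C)=C(CCC(=O)OCC)[C@@H]1C=C | intermediate
13 | 3-[(4S,5S)-4-[(tert-butyldimethylsilyl)oxy]-5-ethenyl-2-methylcyclopent-1-en-1-yl]-N-methoxy-N-methylpropanamide | CC(C)(C)[Si](C)(C)O[C@H]1CC(C)=C(CCC(=O)N(C)OC)[C@@H]1C=C | intermediate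
14 | 5-[(4S,5S)-4-[(tert-butyldimethylsilyl)oxy]-5-ethenyl-2-methylcyclopent-1-en-1-yl]pent-1-en-3-one | CC(C)(C)[Si](C)(C)O[C@H]1CC(C)=C(CCC(=O)C=C)[C@@H]1C=C | intermediate
15 | 2α-[(tert-butyldimethylsilyl)oxy]-11,12,13,14-tetranor-1αH-guaia-4,9-dien-8-one | CC(C)(C)[Si](C)(C)O[C@H]1CC(C)=C2CCC(=O)C=C[C@H]12 | intermediate
16 | lithium 7,9-dien-8-olate of 15 (cross-conjugated dienolate) | CC(C)(C)[Si](C)(C)O[C@H]1CC(C)=C2CC=C(O[Li])C=C[C@H]12 | intermediate
17 | 7ξ-[(dimethylamino)methyl]-2α-[(tert-butyldimethylsilyl)oxy]-11,12,13,14-tetranor-1αH-guaia-4,9-dien-8-one (C7 epimers) | CC(C)(C)[Si](C)(C)O[C@H]1CC(C)=C2CC(CN(C)C)C(=O)C=C[C@H]12 | intermediate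
18 | bromomagnesium 8-en-8-olate of 19 (10α-methyl, C8=C9) | CC(C)(C)[Si](C)(C)O[C@H]1CC(C)=C2CC(CN(C)C)C(O[Mg]Br)=C[C@@H](C)[C@H]12 | intermediate
19 | 7ξ-[(dimethylamino)methyl]-2α-[(tert-butyldimethylsilyl)oxy]-11,12,13-trinor-1αH,10βH-guai-4-en-8-one (C7 epimers) | CC(C)(C)[Si](C)(C)O[C@H]1CC(C)=C2CC(CN(C)C)C(=O)C[C@@H](C)[C@H]12 | intermediate
20 | N-methyl quaternary ammonium iodide of 19 | CC(C)(C)[Si](C)(C)O[C@H]1CC(C)=C2CC(C[N+](C)(C)C)C(=O)C[C@@H](C)[C@H]12.[I-] | intermediate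
21 | 7-methylidene-2α-[(tert-butyldimethylsilyl)oxy]-11,12,13-trinor-1αH,10βH-guai-4-en-8-one | CC(C)(C)[Si](C)(C)O[C@H]1CC(C)=C2CC(=C)C(=O)C[C@@H](C)[C@H]12 | intermediate
22 | 7-methylidene-2α-[(tert-butyldimethylsilyl)oxy]-11,12,13-trinor-1αH,8αH,10βH-guai-4-en-8β-ol | CC(C)(C)[Si](C)(C)O[C@H]1CC(C)=C2CC(=C)[C@H](O)C[C@@H](C)[C@H]12 | intermediate
23 | 7-methylidene-2α-[(tert-butyldimethylsilyl)oxy]-11,12,13-trinor-1αH,8αH,10βH-guai-4-en-8β-yl prop-2-enoate | CC(C)(C)[Si](C)(C)O[C@H]1CC(C)=C2CC(=C)[C@H](OC(=O)C=C)C[C@@H](C)[C@H]12 | intermediate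
24 | 2α-[(tert-butyldimethylsilyl)oxy]-13-nor-1αH,8αH,10βH-guaia-4,7(11)-dien-12,8β-olide | CC(C)(C)[Si](C)(C)O[C@H]1CC(C)=C2CC3=CC(=O)O[C@@H]3C[C@@H](C)[C@H]12 | intermediate
25 | 2α-[(tert-butyldimethylsilyl)oxy]-13-nor-1αH,7αH,8αH,10βH-guai-4-en-12,8β-olide | CC(C)(C)[Si](C)(C)O[C@H]1CC(C)=C2C[C@H]3[C@@H](C[C@@H](C)[C@H]12)OC(=O)C3 | intermediate
26 | lithium enolate of 25 | CC(C)(C)[Si](C)(C)O[C@H]1CC(C)=C2C[C@H]3[C@@H](C[C@@H](C)[C@H]12)OC(O[Li])=C3 | intermediate
27 | (11R)-11-hydroxy-2α-[(tert-butyldimethylsilyl)oxy]-13-nor-1αH,7αH,8αH,10βH-guai-4-en-12,8β-olide (11-OH cis to H-7) | CC(C)(C)[Si](C)(C)O[C@H]1CC(C)=C2C[C@H]3[C@@H](C[C@@H](C)[C@H]12)OC(=O)[C@@H]3O | intermediate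
28 | (11R)-11-[(2-methoxypropan-2-yl)oxy]-2α-[(tert-butyldimethylsilyl)oxy]-13-nor-1αH,7αH,8αH,10βH-guai-4-en-12,8β-olide | CC(C)(C)[Si](C)(C)O[C@H]1CC(C)=C2C[C@H]3[C@@H](C[C@@H](C)[C@H]12)OC(=O)[C@@H]3OC(C)(C)OC | intermediate
29 | lithium enolate of 28 | CC(C)(C)[Si](C)(C)O[C@H]1CC(C)=C2C[C@H]3[C@@H](C[C@@H](C)[C@H]12)OC(O[Li])=C3OC(C)(C)OC | intermediate
30 | (11S)-11-[(2-methoxypropan-2-yl)oxy]-2α-[(tert-butyldimethylsilyl)oxy]-1αH,7αH,8αH,10βH-guai-4-en-12,8β-olide | CC(C)(C)[Si](C)(C)O[C@H]1CC(C)=C2C[C@H]3[C@@H](C[C@@H](C)[C@H]12)OC(=O)[C@@]3(C)OC(C)(C)OC | intermediate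
31 | (11S)-2α-hydroxy-11-[(2-methoxypropan-2-yl)oxy]-1αH,7αH,8αH,10βH-guai-4-en-12,8β-olide | O[C@H]1CC(C)=C2C[C@H]3[C@@H](C[C@@H](C)[C@H]12)OC(=O)[C@@]3(C)OC(C)(C)OC | intermediate
32 | (11S)-4α,5α-epoxy-2α-hydroxy-11-[(2-methoxypropan-2-yl)oxy]-1αH,7αH,8αH,10βH-guaian-12,8β-olide | O[C@H]1C[C@@]2(C)O[C@]23C[C@H]4[C@@H](C[C@@H](C)[C@H]13)OC(=O)[C@@]4(C)OC(C)(C)OC | intermediate
33 | (11S)-4α,5α-epoxy-2α,11-dihydroxy-1αH,7αH,8αH,10βH-guaian-12,8β-olide | O[C@H]1C[C@@]2(C)O[C@]23C[C@H]4[C@@H](C[C@@H](C)[C@H]13)OC(=O)[C@@]4(C)O | intermediate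
34 | (11S)-5β,11-epoxy-2α,4α-dihydroxy-1αH,7αH,8αH,10βH-guaian-12,8β-olide | O[C@H]1C[C@@](C)(O)[C@@]23C[C@H]4[C@@H](C[C@@H](C)[C@H]12)OC(=O)[C@@]4(C)O3 | intermediate
35 | angelic acid, (Z)-2-methylbut-2-enoic acid | C/C=C(/C)C(=O)O | starting material
36 | angelic 2,4,6-trichlorobenzoic anhydride | C/C=C(/C)C(=O)OC(=O)c1c(Cl)cc(Cl)cc1Cl | intermediate
37 | (1R,2S,4R,5R,7S,8R,10R,11S)-2α-angeloyloxy-5β,11-epoxy-4α-hydroxy-1αH,7αH,8αH,10βH-guaian-12,8β-olide (CNP0293659.1) | C/C=C(/C)C(=O)O[C@H]1C[C@@](C)(O)[C@@]23C[C@H]4[C@@H](C[C@@H](C)[C@H]12)OC(=O)[C@@]4(C)O3 | target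

**Totals**
Total step count: 25. Longest linear sequence: 25 steps (1 to 37); 7 and 35 enter in steps 6 and 25.

**Steps most likely to fail, and fallbacks**

Step 13 (facial selectivity of the methyl 1,4-addition at C10). If the methyl group enters from the β face, the C10 methyl is instead delivered intramolecularly, setting out from 15. Reduction of 15 with (S)-2-methyl-CBS-oxazaborolidine and catecholborane (here the C9 alkenyl side is the large group) gives the 8α-allylic alcohol F1. Hydroxyl-directed Simmons–Smith cyclopropanation (Et2Zn, CH2I2) places the new methylene on the α face and gives the cyclopropyl carbinol F2. Dess–Martin oxidation gives the cyclopropyl ketone F3. LiN(iPr)2 and Eschenmoser's salt aminomethylate C7 only, since the cyclopropyl α-hydrogen is not removed, giving the aminomethyl cyclopropyl ketone F4. Dissolving-metal reduction (Li, liquid NH3, tBuOH) cleaves the exocyclic C9–CH2 bond, turning the α methylene into the 10α-methyl group, and the route is rejoined at 19.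

Step 15 (catalyst-controlled reduction of the labile α-methylene ketone). If selectivity is poor, 21 is reduced under Luche conditions (NaBH4, CeCl3·7H2O, MeOH, −78 °C). The 8β epimer is 22 itself. The 8α epimer, the 8α-allylic alcohol F5, is separated and esterified with acrylic acid under Mitsunobu conditions (PPh3, DIAD) with inversion at C8, so both epimers converge and the route is rejoined at 23.

Step 25 (angeloylation of a hindered secondary alcohol without Z-to-E isomerisation). If tiglate or low conversion is seen, 34 is acylated at O-2 with 2-[bis(2,2,2-trifluoroethoxy)phosphoryl]propanoic acid (DCC, DMAP) to give the phosphonate ester F6. A Still–Gennari olefination with acetaldehyde (KN(SiMe3)2, 18-crown-6, THF, −78 °C) then builds the Z-configured 2-methylbut-2-enoate directly on the substrate, arriving at 37.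

**Further compounds**
F1 | step 13 | 2α-[(tert-butyldimethylsilyl)oxy]-11,12,13,14-tetranor-1αH,8βH-guaia-4,9-dien-8α-ol | CC(C)(C)[Si](C)(C)O[C@H]1CC(C)=C2CC[C@@H](O)C=C[C@H]12
F2 | step 13 | 9α,10α-methano-2α-[(tert-butyldimethylsilyl)oxy]-11,12,13,14-tetranor-1αH-guai-4-en-8α-ol (cyclopropane cis to the 8-OH) | CC(C)(C)[Si](C)(C)O[C@H]1CC(C)=C2CC[C@@H](O)[C@H]3C[C@H]3[C@H]12
F3 | step 13 | 9α,10α-methano-2α-[(tert-butyldimethylsilyl)oxy]-11,12,13,14-tetranor-1αH-guai-4-en-8-one | CC(C)(C)[Si](C)(C)O[C@H]1CC(C)=C2CCC(=O)[C@H]3C[C@H]3[C@H]12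
F4 | step 13 | 7ξ-[(dimethylamino)methyl]-9α,10α-methano-2α-[(tert-butyldimethylsilyl)oxy]-11,12,13,14-tetranor-1αH-guai-4-en-8-one | CC(C)(C)[Si](C)(C)O[C@H]1CC(C)=C2CC(CN(C)C)C(=O)[C@H]3C[C@H]3[C@H]12
F5 | step 15 | 7-methylidene-2α-[(tert-butyldimethylsilyl)oxy]-11,12,13-trinor-1αH,8βH,10βH-guai-4-en-8α-ol | CC(C)(C)[Si](C)(C)O[C@H]1CC(C)=C2CC(=C)[C@@H](O)C[C@@H](C)[C@H]12
F6 | step 25 | 2-O-{2-[bis(2,2,2-trifluoroethoxy)phosphoryl]propanoyl} derivative of 34 (phosphonate α-carbon unassigned) | CC(C(=O)O[C@H]1C[C@@](C)(O)[C@@]23C[C@H]4[C@@H](C[C@@H](C)[C@H]12)OC(=O)[C@@]4(C)O3)P(=O)(OCC(F)(F)F)OCC(F)(F)F
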